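Ring A is obtained by contracting a cycloheptene. The key step exploits the quaternary C4 of ring A, which carries C19 next to the ring-fusion atom C5: in the precursor C19 is still a ring member. A trans-fused six–seven bicycle, built from (R)-carvone by two alkylations at C10 and ring-closing metathesis onto the isopropenyl group (C4, C18), is epoxidised on the β face across C4–C19. A bulky aluminium Lewis acid then moves C3 from C19 to C4; this single operation closes the C3–C4 bond, makes ring A six-membered, sets the C4 configuration and releases C19 as the aldehyde. C9 is homologated afterwards and the Z side chain is joined by B-alkyl Suzuki coupling.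

Key step: step 5

Remarks: Locants follow labdane numbering (C1–C10 decalin, C11–C16 side chain, C17 on C8, C18 and C19 on C4, C20 on C10); β is the face of the C20 methyl group. The seven-membered ring of compounds 5–7 is C10–C1–C2–C3–C19–C4–C5. Compound 2 is carried on as the mixture of epimers at C10, because C10 is re-enolised in step 2. Compounds 1, 3, 10 and 15 and all reagents are taken as commercial.

Step 1
Reactants: 1 (R)-(−)-carvone
Product: 2 6-methylcarvone (both epimers at the new methyl-bearing carbon)
Conditions: LiN(iPr)2, THF, −78 °C; MeI, −78 to 0 °C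
Reagents that add atoms: iodomethane, CI
Why: Kinetic deprotonation at the α′ carbon (future C10) gives the cross-conjugated lithium enolate, which is C-methylated (enolate alkylation); the configuration at this carbon is fixed only in step 2.

Step 2
Reactants: 2 6-methylcarvone; 3 5-iodopent-1-ene
Product: 4 (5S,6S)-2,6-dimethyl-6-(pent-4-en-1-yl)-5-(prop-1-en-2-yl)cyclohex-2-en-1-one
Conditions: LiN(iPr)2, THF, −78 to −20 °C; then 3, HMPA, −78 °C to rt
Reagents that add atoms: none
Why: Enolate alkylation of the fully substituted lithium enolate, in which the iodide should approach anti to the neighbouring isopropenyl group on C5, so that quaternary C10 carries the methyl cis and the pentenyl chain trans to isopropenyl.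

Step 3
Reactants: 4 (5S,6S)-2,6-dimethyl-6-(pent-4-en-1-yl)-5-(prop-1-en-2-yl)cyclohex-2-en-1-one
Product: 5 trans-fused bicyclic dienone (10β-methyl, 5α-H)
Conditions: second-generation Grubbs catalyst (5 mol%), CH2Cl2 (0.005 M), 40 °C
Reagents that add atoms: none
Why: Ring-closing olefin metathesis between the terminal alkene and the isopropenyl group should close the trans-fused cycloheptene with the trisubstituted C4=C19 double bond, the conjugated C7=C8 alkene being inert.

Step 4
Reactants: 5 trans-fused bicyclic dienone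
Product: 7 β-epoxide of dienone 5 (oxygen on C4 and C19 cis to the C20 methyl), via bromohydrin 6 (not isolated)
Conditions: NBS, THF/H2O, 0 °C; then K2CO3, MeOH, rt
Reagents that add atoms: N-bromosuccinimide, O=C1CCC(=O)N1Br; water, O
Why: Bromohydrin formation followed by intramolecular Williamson closure: the bromonium ion should form on the open α face of the electron-rich C4=C19 alkene (the β face is shielded by the axial C20 methyl), water opens it at tertiary C4 from the β face, and base closes the β-epoxide with inversion at C19.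

Step 5
Reactants: 7 β-epoxide of dienone 5
Product: 8 9-oxo-11,12,13,14,15,16-hexanorlabd-7-en-19-al (4β-formyl, 4α-methyl)
Conditions: MeAl(OC6H2-4-Br-2,6-tBu2)2 (20 mol%), CH2Cl2, −78 to −20 °C
Reagents that add atoms: none
Why: The bulky aluminium Lewis acid binds the epoxide oxygen and ionises the tertiary C4–O bond, and C3 migrates from C19 to C4 on the face opposite the departing oxygen while C19 becomes the aldehyde carbon (Meinwald rearrangement with 1,2-alkyl shift, a semipinacol ring contraction). The closest known reaction is the rearrangement of 1-methylcycloalkene oxides to 1-methylcycloalkanecarbaldehydes promoted by bulky aluminium aryloxides. No ring is closed by cyclisation: the seven-membered ring C10–C1–C2–C3–C19–C4–C5 contracts to six-membered ring A by a suprafacial 1,2-shift, and C19 leaves the ring. The new stereocentre C4 is controlled by the epoxide configuration, because migration with inversion at C4 places C19 on the β face where the oxygen was and leaves the C18 methyl α. The step needs alkyl shift instead of hydride shift from C19 (which would give the cycloheptanone) and cleavage of the tertiary, not the secondary, C–O bond; the hindered Lewis acid disfavours the conformer required for hydride shift, and the cation-stabilising tertiary C4 secures the regiochemistry.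

Step 6
Reactants: 8 9-oxo-11,12,13,14,15,16-hexanorlabd-7-en-19-al
Product: 9 19-hydroxy-11,12,13,14,15,16-hexanorlabd-7-en-9-one
Conditions: NaBH4 (0.3 equiv), MeOH/CH2Cl2, −40 °C
Reagents that add atoms: none
Why: Chemoselective borohydride reduction of the aldehyde in the presence of the hindered conjugated C9 ketone next to quaternary C10; no stereocentre is formed.

Step 7
Reactants: 9 19-hydroxy-11,12,13,14,15,16-hexanorlabd-7-en-9-one; 10 tigloyl chloride
Product: 11 9-oxo-11,12,13,14,15,16-hexanorlabd-7-en-19-yl (E)-2-methylbut-2-enoate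
Conditions: pyridine, DMAP (cat.), CH2Cl2, 0 to 40 °C
Reagents that add atoms: none
Why: DMAP-catalysed acylation of the neopentyl primary alcohol with the acid chloride (esterification), which keeps the E geometry of the tigloyl group.

Step 8
Reactants: 11 9-oxo-11,12,13,14,15,16-hexanorlabd-7-en-19-yl (E)-2-methylbut-2-enoate
Product: 12 9β,11-epoxy-12,13,14,15,16-pentanorlabd-7-en-19-yl (E)-2-methylbut-2-enoate (spiro-oxirane, C11 α)
Conditions: Me3S+ I−, n-BuLi, THF, −10 to 0 °C
Reagents that add atoms: trimethylsulfonium iodide, C[S+](C)C.[I-]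
Why: Corey–Chaykovsky epoxidation, in which the sulfonium ylide should add 1,2 to the C9 carbonyl from the α face, anti to the axial C20 methyl, so that C11 is α and the oxygen β.

Step 9
Reactants: 12 9β,11-epoxy-12,13,14,15,16-pentanorlabd-7-en-19-yl (E)-2-methylbut-2-enoate
Product: 13 11-oxo-12,13,14,15,16-pentanorlabd-7-en-19-yl (E)-2-methylbut-2-enoate (9α-H)
Conditions: BF3·OEt2 (20 mol%), CH2Cl2, −78 °C
Reagents that add atoms: none
Why: Meinwald rearrangement of the vinyl epoxide, in which ionisation at the allylic tertiary C9 and 1,2-hydride shift from C11 deliver hydrogen to the α face of C9 and give the β,γ-unsaturated aldehyde with the equatorial 9β-formyl group.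

Step 10
Reactants: 13 11-oxo-12,13,14,15,16-pentanorlabd-7-en-19-yl (E)-2-methylbut-2-enoate
Product: 14 13,14,15,16-tetranorlabda-7,11-dien-19-yl (E)-2-methylbut-2-enoate (9β-vinyl)
Conditions: Ph3PCH3Br, KN(SiMe3)2, THF, −78 to 0 °C
Reagents that add atoms: methyltriphenylphosphonium bromide, C[P+](c1ccccc1)(c1ccccc1)c1ccccc1.[Br-]
Why: Wittig methylenation with the salt-free ylide at low temperature should convert the aldehyde into the vinyl group without epimerising C9 or moving the C7=C8 double bond into conjugation.

Step 11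
Reactants: 15 but-2-ynoic acid
Product: 16 (Z)-3-iodobut-2-enoic acid
Conditions: NaI, AcOH, 110 °C
Reagents that add atoms: sodium iodide, [Na+].[I-]
Why: Anti hydroiodination of the alkynoic acid (conjugate addition of iodide, then protonation) should give the Z acid with iodine cis to the carboxyl group.

Step 12
Reactants: 14 13,14,15,16-tetranorlabda-7,11-dien-19-yl (E)-2-methylbut-2-enoate; 16 (Z)-3-iodobut-2-enoic acid
Product: 18 (13Z)-19-[(E)-2-methylbut-2-enoyloxy]labda-7,13-dien-15-oic acid (target), via alkylborane 17 (not isolated)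
Conditions: 9-BBN, THF, 0 °C to rt; then 16, Pd(dppf)Cl2 (5 mol%), AsPh3, Cs2CO3, DMF/H2O, 50 °C; dilute HCl work-up
Reagents that add atoms: 9-borabicyclo[3.3.1]nonane, B1C2CCCC1CCC2
Why: Hydroboration with 9-BBN is selective for the monosubstituted vinyl group (boron on C12), and the B-alkyl Suzuki–Miyaura coupling with the Z vinyl iodide proceeds with retention, which fixes the 13Z geometry without creating a stereocentre.

Compound list
1 | (R)-(−)-carvone, (5R)-2-methyl-5-(prop-1-en-2-yl)cyclohex-2-en-1-one | CC1=CC[C@H](CC1=O)C(C)=C | starting material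
2 | 6-methylcarvone, (5R)-2,6-dimethyl-5-(prop-1-en-2-yl)cyclohex-2-en-1-one, both C6 epimers | CC1=CC[C@H](C(C)C1=O)C(C)=C | intermediate
3 | 5-iodopent-1-ene | C=CCCCI | starting material
4 | (5S,6S)-2,6-dimethyl-6-(pent-4-en-1-yl)-5-(prop-1-en-2-yl)cyclohex-2-en-1-one (methyl cis, pentenyl trans to isopropenyl) | C=CCCC[C@]1(C)C(=O)C(C)=CC[C@H]1C(C)=C | intermediate
5 | trans-fused bicyclic dienone, 3,4a,9-trimethyl-1,4a,5,6,7,9a-hexahydro-4H-benzo[7]annulen-4-one (C4=C19 and C7=C8 double bonds, C9 ketone, 10β-methyl, 5α-H) | CC1=CCCC[C@]2(C)C(=O)C(C)=CC[C@@H]12 | intermediate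
6 | bromohydrin of 5 (19α-bromo, 4β-hydroxy, 4α-methyl) | C[C@]1(O)[C@H](Br)CCC[C@]2(C)C(=O)C(C)=CC[C@@H]12 | intermediate
7 | β-epoxide of 5 (4β,19β-epoxy, 4α-methyl) | C[C@]12O[C@H]1CCC[C@]3(C)C(=O)C(C)=CC[C@@H]23 | intermediate
8 | 9-oxo-11,12,13,14,15,16-hexanorlabd-7-en-19-al (4β-formyl, 4α-methyl, 5α-H, 10β-methyl) | O=C[C@@]1(C)CCC[C@]2(C)C(=O)C(C)=CC[C@@H]12 | intermediate
9 | 19-hydroxy-11,12,13,14,15,16-hexanorlabd-7-en-9-one | OC[C@@]1(C)CCC[C@]2(C)C(=O)C(C)=CC[C@@H]12 | intermediate
10 | tigloyl chloride, (E)-2-methylbut-2-enoyl chloride | C/C=C(\C)C(Cl)=O | starting material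
11 | 9-oxo-11,12,13,14,15,16-hexanorlabd-7-en-19-yl (E)-2-methylbut-2-enoate | C/C=C(\C)C(=O)OC[C@@]1(C)CCC[C@]2(C)C(=O)C(C)=CC[C@@H]12 | intermediate
12 | 9β,11-epoxy-12,13,14,15,16-pentanorlabd-7-en-19-yl (E)-2-methylbut-2-enoate (spiro-oxirane at C9, C11 α) | C/C=C(\C)C(=O)OC[C@@]1(C)CCC[C@]2(C)[C@]3(CO3)C(C)=CC[C@@H]12 | intermediate
13 | 11-oxo-12,13,14,15,16-pentanorlabd-7-en-19-yl (E)-2-methylbut-2-enoate (9α-H) | C/C=C(\C)C(=O)OC[C@@]1(C)CCC[C@]2(C)[C@@H](C=O)C(C)=CC[C@@H]12 | intermediate
14 | 13,14,15,16-tetranorlabda-7,11-dien-19-yl (E)-2-methylbut-2-enoate (9β-vinyl) | C/C=C(\C)C(=O)OC[C@@]1(C)CCC[C@]2(C)[C@@H](C=C)C(C)=CC[C@@H]12 | intermediate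
15 | but-2-ynoic acid | CC#CC(=O)O | starting material
16 | (Z)-3-iodobut-2-enoic acid | I/C(C)=C\C(=O)O | intermediate
17 | alkylborane, 12-(9-borabicyclo[3.3.1]nonan-9-yl)-13,14,15,16-tetranorlabd-7-en-19-yl (E)-2-methylbut-2-enoate | C/C=C(\C)C(=O)OC[C@@]1(C)CCC[C@]2(C)[C@@H](CCB3C4CCCC3CCC4)C(C)=CC[C@@H]12 | intermediate
18 | (13Z)-19-[(E)-2-methylbut-2-enoyloxy]labda-7,13-dien-15-oic acid | C/C=C(\C)C(=O)OC[C@@]1(C)CCC[C@]2(C)[C@@H](CC/C(C)=C\C(=O)O)C(C)=CC[C@@H]12 | target

Total step count: 12. Longest linear sequence: 11 steps (steps 1–10 and 12).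

Steps most likely to fail

1. Step 5 (key step). A 1,2-hydride shift from C19 to the C4 cation may compete with migration of C3 and give the seven-membered ketone, or a stepwise cationic course may erode the anti stereospecificity at C4. The fallback sets out from 5 and comes back at 9. mCPBA should epoxidise 5 on the open α face to the α-epoxide F1. HBr opens it at tertiary C4 with inversion to the bromohydrin F2 (4β-bromo, 19α-hydroxy). Dess–Martin periodinane gives the α-bromo ketone F3. NaOMe in ether then induces a Favorskii ring contraction: the C3 enolate displaces bromide at C4 with inversion and methoxide opens the cyclopropanone towards C3, which gives the methyl ester F4 with the C4 configuration of 8. LiAlH4 reduces ester and ketone to the diol F5, and MnO2 reoxidises the allylic C9 alcohol to 9.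

2. Step 8. Addition of the ylide to the hindered conjugated C9 carbonyl may be slow, which would allow attack on the tiglate ester or poor facial selectivity; that selectivity also decides the C9 configuration in step 9. The fallback sets out from 11 and comes back at 13. Takai–Lombardo methylenation (Zn, CH2Br2, TiCl4) of the C9 ketone gives the exocyclic diene F6. 9-BBN should add to the methylene group with hydrogen delivered to the α face of C9, giving the alkylborane F7. NaBO3 oxidises this to the primary alcohol F8, and Dess–Martin periodinane gives 13.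

3. Step 12. Transmetalation of the alkylborane may be sluggish in the presence of the free carboxylate partner, so that protodeboronation or β-hydride elimination takes over. The fallback sets out from 14 and comes back at 18. Alkylborane 17 is oxidised with NaBO3 to the primary alcohol F9 and converted with I2, PPh3 and imidazole into the iodide F10. Zinc insertion (Zn, LiCl, THF) gives the alkylzinc iodide F11. Negishi coupling (Pd(dppf)Cl2) with methyl (Z)-3-iodobut-2-enoate F12, made from 16 and trimethylsilyldiazomethane, gives the methyl ester F13, which Me3SnOH (1,2-dichloroethane, 80 °C) should hydrolyse selectively to 18 beside the hindered tiglate.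

Further compounds
F1 | step 5 | α-epoxide of 5 (4α,19α-epoxy, 4β-methyl) | C[C@@]12O[C@@H]1CCC[C@]3(C)C(=O)C(C)=CC[C@@H]23
F2 | step 5 | bromohydrin (4β-bromo, 19α-hydroxy, 4α-methyl) | C[C@]1(Br)[C@H](O)CCC[C@]2(C)C(=O)C(C)=CC[C@@H]12
F3 | step 5 | α-bromo ketone (4β-bromo, C19 ketone in the seven-membered ring) | C[C@]1(Br)C(=O)CCC[C@]2(C)C(=O)C(C)=CC[C@@H]12
F4 | step 5 | methyl 9-oxo-11,12,13,14,15,16-hexanorlabd-7-en-19-oate | COC(=O)[C@@]1(C)CCC[C@]2(C)C(=O)C(C)=CC[C@@H]12
F5 | step 5 | 11,12,13,14,15,16-hexanorlabd-7-ene-9,19-diol (C9 epimers) | OC[C@@]1(C)CCC[C@]2(C)C(O)C(C)=CC[C@@H]12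
F6 | step 8 | 12,13,14,15,16-pentanorlabda-7,9(11)-dien-19-yl (E)-2-methylbut-2-enoate | C/C=C(\C)C(=O)OC[C@@]1(C)CCC[C@]2(C)C(=C)C(C)=CC[C@@H]12
F7 | step 8 | 11-(9-borabicyclo[3.3.1]nonan-9-yl)-12,13,14,15,16-pentanorlabd-7-en-19-yl (E)-2-methylbut-2-enoate | C/C=C(\C)C(=O)OC[C@@]1(C)CCC[C@]2(C)[C@@H](CB3C4CCCC3CCC4)C(C)=CC[C@@H]12
F8 | step 8 | 11-hydroxy-12,13,14,15,16-pentanorlabd-7-en-19-yl (E)-2-methylbut-2-enoate | C/C=C(\C)C(=O)OC[C@@]1(C)CCC[C@]2(C)[C@@H](CO)C(C)=CC[C@@H]12
F9 | step 12 | 12-hydroxy-13,14,15,16-tetranorlabd-7-en-19-yl (E)-2-methylbut-2-enoate | C/C=C(\C)C(=O)OC[C@@]1(C)CCC[C@]2(C)[C@@H](CCO)C(C)=CC[C@@H]12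
F10 | step 12 | 12-iodo-13,14,15,16-tetranorlabd-7-en-19-yl (E)-2-methylbut-2-enoate | C/C=C(\C)C(=O)OC[C@@]1(C)CCC[C@]2(C)[C@@H](CCI)C(C)=CC[C@@H]12
F11 | step 12 | alkylzinc iodide from F10 | C/C=C(\C)C(=O)OC[C@@]1(C)CCC[C@]2(C)[C@@H](CC[Zn]I)C(C)=CC[C@@H]12
F12 | step 12 | methyl (Z)-3-iodobut-2-enoate | I/C(C)=C\C(=O)OC
F13 | step 12 | methyl (13Z)-19-[(E)-2-methylbut-2-enoyloxy]labda-7,13-dien-15-oate | C/C=C(\C)C(=O)OC[C@@]1(C)CCC[C@]2(C)[C@@H](CC/C(C)=C\C(=O)OC)C(C)=CC[C@@H]12
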